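The interflavan bond C4–C6 is made last, from a C4 cation of the upper unit and C8-brominated gallocatechin. The upper pyran ring C (O1, C2, C3, C4, C4a, C8a) is not cyclised but grown from a benzofuran: a Lewis-acid α-ketol shift moves the C2–C3 bond of a 3-formyl-3-hydroxy-2-aryl-2,3-dihydrobenzofuran onto the formyl carbon. The step exploits the C3 hydroxyl beside benzylic C4: the product is the ketol whose C4 ketone is conjugated with ring A. One operation enlarges the ring, carries C2 over with retention and erases the tertiary carbinol centre. The precursor needs one defined stereocentre, set by asymmetric C–H insertion.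

Key step: step 7

Assumption (stereochemistry): Rh2(R-PTTL)4 is taken to give the (2S,3R)-cis insertion product in step 4; if the sense of induction is the opposite, the mirror-image complex Rh2(S-PTTL)4 is used instead.
Assumption (materials): (+)-gallocatechin, 5-(benzyloxy)-2-bromophenol, [3,4,5-tris(benzyloxy)phenyl]methanol and the silyl ketene acetal of methyl acetate are taken as purchasable.

Step 1
Reactants: 1 5-(benzyloxy)-2-bromophenol; 2 [3,4,5-tris(benzyloxy)phenyl]methanol
Product: 3 4-(benzyloxy)-1-bromo-2-{[3,4,5-tris(benzyloxy)phenyl]methoxy}benzene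
Conditions: PPh3, DIAD, THF, 0 °C to rt
Reagents that add atoms: none
Why: Mitsunobu etherification of the acidic ortho-bromophenol with the primary benzylic alcohol should give the aryl benzyl ether without touching the existing benzyl ethers; no stereocentre is formed.

Step 2
Reactants: 3 4-(benzyloxy)-1-bromo-2-{[3,4,5-tris(benzyloxy)phenyl]methoxy}benzene; 4 tert-butyl[(1-methoxyethenyl)oxy]dimethylsilane
Product: 5 methyl 2-[4-(benzyloxy)-2-{[3,4,5-tris(benzyloxy)phenyl]methoxy}phenyl]acetate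
Conditions: Pd(dba)2 (2 mol %), P(t-Bu)3 (4 mol %), ZnF2 (0.5 equiv), DMF, 80 °C
Reagents that add atoms: none
Why: Palladium-catalysed α-arylation of an ester enolate equivalent (silyl ketene acetal activated by ZnF2) should replace bromine by the CH2CO2Me group under conditions that leave benzyl ethers intact; no stereocentre is formed.

Step 3
Reactants: 5 methyl 2-[4-(benzyloxy)-2-{[3,4,5-tris(benzyloxy)phenyl]methoxy}phenyl]acetate
Product: 6 methyl 2-[4-(benzyloxy)-2-{[3,4,5-tris(benzyloxy)phenyl]methoxy}phenyl]-2-diazoacetate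
Conditions: p-ABSA, DBU, MeCN, 0 °C to rt
Reagents that add atoms: 4-acetamidobenzenesulfonyl azide (p-ABSA), CC(=O)Nc1ccc(cc1)S(=O)(=O)N=[N+]=[N-]
Why: Regitz diazo transfer to the benzylic, ester-activated methylene should give the aryldiazoacetate; no stereocentre is formed.

Step 4
Reactants: 6 methyl 2-[4-(benzyloxy)-2-{[3,4,5-tris(benzyloxy)phenyl]methoxy}phenyl]-2-diazoacetate
Product: 7 methyl (2S,3R)-6-(benzyloxy)-2-[3,4,5-tris(benzyloxy)phenyl]-2,3-dihydro-1-benzofuran-3-carboxylate (2,3-cis)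
Conditions: Rh2(R-PTTL)4 [dirhodium tetrakis(N-phthaloyl-(R)-tert-leucinate)] (1 mol %), toluene, −78 °C
Reagents that add atoms: none
Why: The chiral dirhodium carboxylate should generate a donor/acceptor carbenoid that inserts into the ether-activated benzylic C–H bond five atoms away (intramolecular 1,5-C–H insertion closing the dihydrofuran ring), the catalyst setting C2 and the concerted, kinetically cis-selective insertion setting C3.

Step 5
Reactants: 7 methyl (2S,3R)-6-(benzyloxy)-2-[3,4,5-tris(benzyloxy)phenyl]-2,3-dihydro-1-benzofuran-3-carboxylate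
Product: 9 methyl (2R,3S)-6-(benzyloxy)-3-hydroxy-2-[3,4,5-tris(benzyloxy)phenyl]-2,3-dihydro-1-benzofuran-3-carboxylate, via potassium ester enolate 8 (not isolated)
Conditions: KHMDS, THF, −78 °C; 2-(phenylsulfonyl)-3-phenyloxaziridine, −78 °C; AcOH quench
Reagents that add atoms: 2-(phenylsulfonyl)-3-phenyloxaziridine, O=S(=O)(c1ccccc1)N1OC1c1ccccc1
Why: Enolate hydroxylation with an N-sulfonyloxaziridine should deliver oxygen to the face of the planar enolate 8 opposite the C2 aryl group, giving the 3S carbinol (hydroxyl trans to the aryl group), while C2 is untouched and changes its descriptor from S to R only because the CIP priorities change.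

Step 6
Reactants: 9 methyl (2R,3S)-6-(benzyloxy)-3-hydroxy-2-[3,4,5-tris(benzyloxy)phenyl]-2,3-dihydro-1-benzofuran-3-carboxylate
Product: 10 (2R,3S)-6-(benzyloxy)-3-hydroxy-2-[3,4,5-tris(benzyloxy)phenyl]-2,3-dihydro-1-benzofuran-3-carbaldehyde
Conditions: DIBAL-H (i-Bu2AlH, 2.2 equiv), CH2Cl2, −78 °C; Rochelle salt work-up
Reagents that add atoms: none
Why: Partial ester reduction with DIBAL-H at −78 °C should stop at the aluminium-chelated hemiacetal of the α-alkoxy ester and release the aldehyde on work-up; no stereocentre changes.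

Step 7
Reactants: 10 (2R,3S)-6-(benzyloxy)-3-hydroxy-2-[3,4,5-tris(benzyloxy)phenyl]-2,3-dihydro-1-benzofuran-3-carbaldehyde
Product: 11 (2R,3R)-7-(benzyloxy)-3-hydroxy-2-[3,4,5-tris(benzyloxy)phenyl]-2,3-dihydro-4H-chromen-4-one (2,3-trans)
Conditions: Sc(OTf)3 (10 mol %), 4 Å MS, CH2Cl2, 0 °C to rt
Reagents that add atoms: none
Why: Sc(OTf)3 binds the formyl oxygen and the tertiary hydroxyl of 10 as a five-membered chelate, and the C2–C3 ring bond, nearly parallel to the carbonyl π* orbital, shifts suprafacially from the carbinol carbon to the formyl carbon while the carbinol becomes the ketone (α-ketol or acyloin rearrangement). The closest known reaction type is the ring enlargement of 1-hydroxycycloalkanecarbaldehydes to 2-hydroxycycloalkanones and the D-homoannulation of 17-hydroxy-20-ketosteroids. No ring is closed by cyclisation: the five-membered ring O1–C2–C3–C3a–C7a is enlarged by one atom, the formyl carbon entering between C2 and the old C3, which becomes C4 (mode of ring formation: 1,2-shift of an endocyclic bond to an exocyclic carbon). C2 migrates with retention and stays R; the new carbinol centre C3 is set by the chelate, in which the formyl oxygen is syn to the hydroxyl and C2 reaches the formyl carbon from the face that leaves the new hydroxyl trans to the 2-aryl group (3R), which is also the thermodynamically preferred diequatorial ketol, while the old carbinol centre becomes sp2 so that its configuration no longer matters. The step needs migration to win over dehydration to the aromatic benzofuran and over heterolysis at C2; the gain from aldehyde to para-alkoxyaryl ketone and from five- to six-membered ring, together with a non-protic chelating acid that keeps the hydroxyl bound, should secure this. Should the aryl bond C3–C3a migrate instead, the regioisomeric ketol would tautomerise through the common enediol to the same product.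

Step 8
Reactants: 11 (2R,3R)-7-(benzyloxy)-3-hydroxy-2-[3,4,5-tris(benzyloxy)phenyl]-2,3-dihydro-4H-chromen-4-one
Product: 12 (2R,3S,4R)-7-(benzyloxy)-2-[3,4,5-tris(benzyloxy)phenyl]-3,4-dihydro-2H-chromene-3,4-diol
Conditions: NaBH4, THF/MeOH, 0 °C
Reagents that add atoms: none
Why: Borohydride reduction of the aryl ketone should give mainly the 3,4-trans diol (4R) by axial hydride attack, as is usual for 2,3-trans dihydroflavonols, and the C4 configuration is of no consequence because C4 is ionised in step 11.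

Step 9
Reactants: 13 (+)-gallocatechin
Product: 14 (2R,3S)-5,7-bis(benzyloxy)-2-[3,4,5-tris(benzyloxy)phenyl]-3,4-dihydro-2H-chromen-3-ol
Conditions: BnBr (5.5 equiv), K2CO3, DMF, argon, 0 °C to rt
Reagents that add atoms: benzyl bromide, BrCc1ccccc1
Why: Williamson etherification with K2CO3 should benzylate the five phenols selectively over the much less acidic secondary alcohol under exclusion of oxygen; the stereocentres are untouched.

Step 10
Reactants: 14 (2R,3S)-5,7-bis(benzyloxy)-2-[3,4,5-tris(benzyloxy)phenyl]-3,4-dihydro-2H-chromen-3-ol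
Product: 15 (2R,3S)-5,7-bis(benzyloxy)-8-bromo-2-[3,4,5-tris(benzyloxy)phenyl]-3,4-dihydro-2H-chromen-3-ol
Conditions: NBS (1.0 equiv), CH2Cl2, −78 °C to 0 °C
Reagents that add atoms: N-bromosuccinimide, O=C1CCC(=O)N1Br
Why: Electrophilic aromatic bromination of the 5,7-dioxygenated ring should occur at C8, the more reactive of its two free positions, and so block it against later C–C bond formation; the stereocentres are untouched.

Step 11
Reactants: 12 (2R,3S,4R)-7-(benzyloxy)-2-[3,4,5-tris(benzyloxy)phenyl]-3,4-dihydro-2H-chromene-3,4-diol; 15 (2R,3S)-5,7-bis(benzyloxy)-8-bromo-2-[3,4,5-tris(benzyloxy)phenyl]-3,4-dihydro-2H-chromen-3-ol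
Product: 17 (2R,3S,4S)-7-(benzyloxy)-4-{(2R,3S)-5,7-bis(benzyloxy)-8-bromo-3-hydroxy-2-[3,4,5-tris(benzyloxy)phenyl]-3,4-dihydro-2H-chromen-6-yl}-2-[3,4,5-tris(benzyloxy)phenyl]-3,4-dihydro-2H-chromen-3-ol, via flavan-4-yl cation 16 (not isolated)
Conditions: 15 (3 equiv), BF3·OEt2 (0.2 equiv), 4 Å MS, CH2Cl2, −20 °C to 0 °C, slow addition of 12
Reagents that add atoms: none
Why: Lewis-acid ionisation of the benzylic 4-hydroxyl should give cation 16 (stabilised by the para 7-benzyloxy group and O1), which is trapped in a Friedel–Crafts alkylation by C6 of 15, the only free ring position once C8 is blocked, with attack anti to the 3-hydroxyl setting C4 as 4S (3,4-trans) as is usual for 2,3-trans flavan-4-yl cations.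

Step 12
Reactants: 17 (2R,3S,4S)-7-(benzyloxy)-4-{(2R,3S)-5,7-bis(benzyloxy)-8-bromo-3-hydroxy-2-[3,4,5-tris(benzyloxy)phenyl]-3,4-dihydro-2H-chromen-6-yl}-2-[3,4,5-tris(benzyloxy)phenyl]-3,4-dihydro-2H-chromen-3-ol
Product: 18 (2R,3S,4S)-4-[(2R,3S)-3,5,7-trihydroxy-2-(3,4,5-trihydroxyphenyl)-3,4-dihydro-2H-chromen-6-yl]-2-(3,4,5-trihydroxyphenyl)-3,4-dihydro-2H-chromene-3,7-diol (CNP0311915.1)
Conditions: H2 (1 atm), Pd(OH)2/C, Et3N (1.5 equiv), THF/MeOH/H2O, rt
Reagents that add atoms: none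
Why: Catalytic hydrogenolysis should cleave all nine benzyl ethers and the aryl C–Br bond (Et3N taking up the HBr) without affecting the stereocentres or the interflavan bond.

Compound list
1 | 5-(benzyloxy)-2-bromophenol | Oc1cc(OCc2ccccc2)ccc1Br | starting material
2 | [3,4,5-tris(benzyloxy)phenyl]methanol | OCc1cc(OCc2ccccc2)c(OCc2ccccc2)c(OCc2ccccc2)c1 | starting material
3 | 4-(benzyloxy)-1-bromo-2-{[3,4,5-tris(benzyloxy)phenyl]methoxy}benzene | Brc1ccc(OCc2ccccc2)cc1OCc1cc(OCc2ccccc2)c(OCc2ccccc2)c(OCc2ccccc2)c1 | intermediate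
4 | tert-butyl[(1-methoxyethenyl)oxy]dimethylsilane (silyl ketene acetal of methyl acetate) | COC(=C)O[Si](C)(C)C(C)(C)C | starting material
5 | methyl 2-[4-(benzyloxy)-2-{[3,4,5-tris(benzyloxy)phenyl]methoxy}phenyl]acetate | COC(=O)Cc1ccc(OCc2ccccc2)cc1OCc1cc(OCc2ccccc2)c(OCc2ccccc2)c(OCc2ccccc2)c1 | intermediate
6 | methyl 2-[4-(benzyloxy)-2-{[3,4,5-tris(benzyloxy)phenyl]methoxy}phenyl]-2-diazoacetate | COC(=O)C(=[N+]=[N-])c1ccc(OCc2ccccc2)cc1OCc1cc(OCc2ccccc2)c(OCc2ccccc2)c(OCc2ccccc2)c1 | intermediate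
7 | methyl (2S,3R)-6-(benzyloxy)-2-[3,4,5-tris(benzyloxy)phenyl]-2,3-dihydro-1-benzofuran-3-carboxylate (2,3-cis) | COC(=O)[C@H]1[C@@H](c3cc(OCc4ccccc4)c(OCc4ccccc4)c(OCc4ccccc4)c3)Oc2cc(OCc3ccccc3)ccc21 | intermediate
8 | potassium ester enolate of 7 (C3 planar, C2 as in 7) | COC([O-])=C1[C@@H](c3cc(OCc4ccccc4)c(OCc4ccccc4)c(OCc4ccccc4)c3)Oc2cc(OCc3ccccc3)ccc21.[K+] | intermediate
9 | methyl (2R,3S)-6-(benzyloxy)-3-hydroxy-2-[3,4,5-tris(benzyloxy)phenyl]-2,3-dihydro-1-benzofuran-3-carboxylate (hydroxyl trans to the 2-aryl group) | COC(=O)[C@@]1(O)[C@@H](c3cc(OCc4ccccc4)c(OCc4ccccc4)c(OCc4ccccc4)c3)Oc2cc(OCc3ccccc3)ccc21 | intermediate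
10 | (2R,3S)-6-(benzyloxy)-3-hydroxy-2-[3,4,5-tris(benzyloxy)phenyl]-2,3-dihydro-1-benzofuran-3-carbaldehyde | O=C[C@@]1(O)[C@@H](c3cc(OCc4ccccc4)c(OCc4ccccc4)c(OCc4ccccc4)c3)Oc2cc(OCc3ccccc3)ccc21 | intermediate
11 | (2R,3R)-7-(benzyloxy)-3-hydroxy-2-[3,4,5-tris(benzyloxy)phenyl]-2,3-dihydro-4H-chromen-4-one (2,3-trans) | O[C@@H]1[C@@H](c3cc(OCc4ccccc4)c(OCc4ccccc4)c(OCc4ccccc4)c3)Oc2cc(OCc3ccccc3)ccc2C1=O | intermediate
12 | (2R,3S,4R)-7-(benzyloxy)-2-[3,4,5-tris(benzyloxy)phenyl]-3,4-dihydro-2H-chromene-3,4-diol | O[C@@H]1[C@@H](c3cc(OCc4ccccc4)c(OCc4ccccc4)c(OCc4ccccc4)c3)Oc2cc(OCc3ccccc3)ccc2[C@H]1O | intermediate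
13 | (+)-gallocatechin, (2R,3S)-2-(3,4,5-trihydroxyphenyl)-3,4-dihydro-2H-chromene-3,5,7-triol | Oc1cc(O)c2c(c1)O[C@H](c1cc(O)c(O)c(O)c1)[C@@H](O)C2 | starting material
14 | (2R,3S)-5,7-bis(benzyloxy)-2-[3,4,5-tris(benzyloxy)phenyl]-3,4-dihydro-2H-chromen-3-ol | c1ccccc1COc1cc(OCc3ccccc3)c2c(c1)O[C@H](c1cc(OCc3ccccc3)c(OCc3ccccc3)c(OCc3ccccc3)c1)[C@@H](O)C2 | intermediate
15 | (2R,3S)-5,7-bis(benzyloxy)-8-bromo-2-[3,4,5-tris(benzyloxy)phenyl]-3,4-dihydro-2H-chromen-3-ol | c1ccccc1COc1cc(OCc3ccccc3)c2c(c1Br)O[C@H](c1cc(OCc3ccccc3)c(OCc3ccccc3)c(OCc3ccccc3)c1)[C@@H](O)C2 | intermediate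
16 | (2R,3S)-7-(benzyloxy)-3-hydroxy-2-[3,4,5-tris(benzyloxy)phenyl]-3,4-dihydro-2H-chromen-4-ylium (C4 cation of 12) | O[C@@H]1[C@@H](c3cc(OCc4ccccc4)c(OCc4ccccc4)c(OCc4ccccc4)c3)Oc2cc(OCc3ccccc3)ccc2[CH+]1 | intermediate
17 | (2R,3S,4S)-7-(benzyloxy)-4-{(2R,3S)-5,7-bis(benzyloxy)-8-bromo-3-hydroxy-2-[3,4,5-tris(benzyloxy)phenyl]-3,4-dihydro-2H-chromen-6-yl}-2-[3,4,5-tris(benzyloxy)phenyl]-3,4-dihydro-2H-chromen-3-ol | c1ccccc1COc1ccc2c(c1)O[C@H](c1cc(OCc3ccccc3)c(OCc3ccccc3)c(OCc3ccccc3)c1)[C@@H](O)[C@@H]2c1c(OCc3ccccc3)c(Br)c2c(c1OCc3ccccc3)C[C@H](O)[C@@H](c1cc(OCc3ccccc3)c(OCc3ccccc3)c(OCc3ccccc3)c1)O2 | intermediate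
18 | (2R,3S,4S)-4-[(2R,3S)-3,5,7-trihydroxy-2-(3,4,5-trihydroxyphenyl)-3,4-dihydro-2H-chromen-6-yl]-2-(3,4,5-trihydroxyphenyl)-3,4-dihydro-2H-chromene-3,7-diol | Oc1ccc2c(c1)O[C@H](c1cc(O)c(O)c(O)c1)[C@@H](O)[C@@H]2c1c(O)cc2c(c1O)C[C@H](O)[C@@H](c1cc(O)c(O)c(O)c1)O2 | target

Total step count: 12. Longest linear sequence: 10 steps (steps 1 to 8, then 11 and 12).

Steps most likely to fail

Step 7 (ring expansion). The risks are ionisation of the tertiary benzylic hydroxyl with dehydration to the aromatic benzofuran, heterolysis at C2 with loss of its configuration, and incomplete equilibration to the conjugated trans ketol. The fallback moves the shift onto the O-silylated aldehyde, which has no free hydroxyl, and sets out from 9. Silylation (TESOTf, 2,6-lutidine, CH2Cl2) should give methyl (2R,3S)-6-(benzyloxy)-3-[(triethylsilyl)oxy]-2-[3,4,5-tris(benzyloxy)phenyl]-2,3-dihydro-1-benzofuran-3-carboxylate F1. DIBAL-H at −78 °C should then give (2R,3S)-6-(benzyloxy)-3-[(triethylsilyl)oxy]-2-[3,4,5-tris(benzyloxy)phenyl]-2,3-dihydro-1-benzofuran-3-carbaldehyde F2. The known aluminium-promoted 1,2-shift of α-siloxy aldehydes to α-siloxy ketones (Me2AlCl, CH2Cl2, −78 °C) is irreversible and proceeds with silyl transfer; it should give (2R,3R)-7-(benzyloxy)-3-[(triethylsilyl)oxy]-2-[3,4,5-tris(benzyloxy)phenyl]-2,3-dihydro-4H-chromen-4-one F3. Buffered fluoride (TBAF, AcOH, THF) should free the ketol, and any 2,3-cis material is expected to equilibrate to the trans isomer through the enol. The fallback comes back to the route at 11.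

Step 11 (interflavan coupling). The risks are self-condensation of the electrophile, because the brominated nucleophile is hindered and deactivated, and poor facial selectivity at C4. The fallback is the protecting-group-free condensation of a flavan-3,4-diol with a free flavan-3-ol, and sets out from 11. Hydrogenolysis (H2, Pd/C, EtOAc/MeOH) should give (2R,3R)-3,7-dihydroxy-2-(3,4,5-trihydroxyphenyl)-2,3-dihydro-4H-chromen-4-one F4. NaBH4 in EtOH should give (2R,3S,4R)-2-(3,4,5-trihydroxyphenyl)-3,4-dihydro-2H-chromene-3,4,7-triol F5. Condensation of F5 with an excess of 13 in 0.1 M aqueous HCl at rt, followed by separation of the 4→6 from the 4→8 regioisomer on Sephadex LH-20, comes back to the route at 18.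

Step 6 (partial ester reduction). The risks are over-reduction to the diol and premature, uncontrolled rearrangement of the sensitive α-hydroxy aldehyde during work-up. The fallback sets out from 9. Full reduction with LiAlH4 (THF, 0 °C) should give (2R,3R)-6-(benzyloxy)-3-(hydroxymethyl)-2-[3,4,5-tris(benzyloxy)phenyl]-2,3-dihydro-1-benzofuran-3-ol F6. Parikh–Doering oxidation (SO3·pyridine, DMSO, i-Pr2NEt, 0 °C) should then oxidise only the primary alcohol of F6, the tertiary one being inert. The fallback comes back to the route at 10.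

Further compounds
F1 | step 7 | methyl (2R,3S)-6-(benzyloxy)-3-[(triethylsilyl)oxy]-2-[3,4,5-tris(benzyloxy)phenyl]-2,3-dihydro-1-benzofuran-3-carboxylate | COC(=O)[C@@]1(O[Si](CC)(CC)CC)[C@@H](c3cc(OCc4ccccc4)c(OCc4ccccc4)c(OCc4ccccc4)c3)Oc2cc(OCc3ccccc3)ccc21
F2 | step 7 | (2R,3S)-6-(benzyloxy)-3-[(triethylsilyl)oxy]-2-[3,4,5-tris(benzyloxy)phenyl]-2,3-dihydro-1-benzofuran-3-carbaldehyde | O=C[C@@]1(O[Si](CC)(CC)CC)[C@@H](c3cc(OCc4ccccc4)c(OCc4ccccc4)c(OCc4ccccc4)c3)Oc2cc(OCc3ccccc3)ccc21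
F3 | step 7 | (2R,3R)-7-(benzyloxy)-3-[(triethylsilyl)oxy]-2-[3,4,5-tris(benzyloxy)phenyl]-2,3-dihydro-4H-chromen-4-one | CC[Si](CC)(CC)O[C@@H]1[C@@H](c3cc(OCc4ccccc4)c(OCc4ccccc4)c(OCc4ccccc4)c3)Oc2cc(OCc3ccccc3)ccc2C1=O
F4 | step 11 | (2R,3R)-3,7-dihydroxy-2-(3,4,5-trihydroxyphenyl)-2,3-dihydro-4H-chromen-4-one | O[C@@H]1[C@@H](c2cc(O)c(O)c(O)c2)Oc2cc(O)ccc2C1=O
F5 | step 11 | (2R,3S,4R)-2-(3,4,5-trihydroxyphenyl)-3,4-dihydro-2H-chromene-3,4,7-triol | O[C@@H]1[C@@H](c2cc(O)c(O)c(O)c2)Oc2cc(O)ccc2[C@H]1O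
F6 | step 6 | (2R,3R)-6-(benzyloxy)-3-(hydroxymethyl)-2-[3,4,5-tris(benzyloxy)phenyl]-2,3-dihydro-1-benzofuran-3-ol | OC[C@@]1(O)[C@@H](c3cc(OCc4ccccc4)c(OCc4ccccc4)c(OCc4ccccc4)c3)Oc2cc(OCc3ccccc3)ccc21
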